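# Synthesis plan for CNP0200738.1 (compound 32) through a phosphine-catalysed allenoate–enone (3+2) annulation

## The problem

Atom numbering used throughout: ethyl C1–C2 on C3; dienyl carbons C4–C7 from C3 to the phenyl ring; six-membered ring C3–C8=C9–C10–C14–C15 (methyl on C9); five-membered ring C10–C11–C12=C13–C14 (methyls on C11 and C13); C15 carries a methyl group and the carboxyl carbon C16. TBS = tert-butyl(dimethyl)silyl.

Target 32 is (1R,3aR,4R,5S,7aS)-5-ethyl-1,3,4,7-tetramethyl-5-[(1E,3E)-4-phenylbuta-1,3-dien-1-yl]-3a,4,5,7a-tetrahydro-1H-indene-4-carboxylic acid, a cyclohexene trans-fused along C10–C14 to a cyclopentene. Its five stereocentres are contiguous (C3, C15, C14, C10, C11). Two of them, C3 and C15, are adjacent quaternary carbons whose carbon substituents C4 and C16 are cis. No other centre can set this pair, so it has to be made first and with absolute control. Once it exists, C15 can direct bond formation at its neighbour C14; C10 follows C14 through alkene geometry and can be equilibrated while C9 is a carbonyl; C11 is fixed in the same event as C10. The phenylbutadiene will not survive metathesis catalysts, strong acid or radical conditions and must arrive late. The carboxyl group sits on a carbon hemmed in by C3 and C14, so an ester there resists hydroxide; it also lies cis to C4, so a free C4 hydroxyl can lactonise onto it. The feature that opens the molecule is the cyclopentene: alkene at C12=C13, carbon substituents on C11 and C13, and trans exocyclic bonds at C10 and C14. This is the imprint of an allenoate three-carbon unit (C11–C12–C13) added across an (E)-alkene C10=C14. If C9 is a ketone, that alkene is an enone, and the same carbonyl later supplies the C8=C9 alkene.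

## Retrosynthesis

**C16 ester and C4=C5 (32 ⇒ 31 ⇒ 29 + 30).** The acid is kept to the end as the 2-(trimethylsilyl)ethyl ester 31, and 31 is cut at C4=C5 into aldehyde 29 and diethyl cinnamylphosphonate 30. Cutting here, not at C6=C7, keeps the phenyl half as a purchasable reagent and puts the whole diene on after every step it would not tolerate. The precursor loses nine carbons and its most fragile group. The forward olefination must give the E alkene at a neopentyl, non-enolisable aldehyde. The ester must fall to fluoride, because hydroxide cannot reach its carbonyl.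

**Oxidation levels at C4 and C13 (29 ⇒ 28 ⇒ 27 ⇒ 25 via 26 ⇒ 24).** No skeletal bond is cut. C4 goes back to a silyl ether, and the C13 methyl goes back to the ester that the annulation needs as activating group. A lactone between the C4 oxygen and C16 was considered as a joint protecting group and rejected: its carbonyl would be C16, so reduction to the lactol would expose the aldehyde on the wrong carbon. The C4 oxygen therefore stays silylated until the rings are complete and is then oxidised at once. The forward steps ask for discrimination between the conjugated C13 ester and the buried C16 ester, and for hydride displacement without allylic shift.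

**C8=C9 (24 ⇒ 23 ⇒ 22).** The six-membered ring is opened at C8=C9 by a metathesis transform, and the isopropenyl group of 23 is traced to the C9 ketone of 22. Opening at C3–C8 would mean creating quaternary C3 during cyclisation; opening at C9–C10 or C14–C15 would cut next to a stereocentre. C8=C9 is the only ring bond whose formation touches no stereocentre. The precursor is monocyclic and carries the carbonyl that the annulation needs. The forward steps ask for methylenation of a hindered ketone and closure of a trans-fused ring from two hindered alkenes.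

**C13–C14 and C10–C11 (22 ⇒ 17 + 21).** This is the key disconnection: the cyclopentene is taken apart into (E)-enone 17 and ethyl penta-2,3-dienoate 21.
- It removes a ring, two C–C bonds and three stereocentres, and leaves an acyclic enone whose only stereocentres are the C3–C15 pair.
- A cut at C10–C14 plus C12-centred bonds (Alternative 3) would deliver the wrong oxidation pattern in the five-membered ring.
- The forward reaction needs α-regiochemistry of the phosphonium dienolate, attack on one face of C14 under the influence of C15, and the C11 methyl trans to the acetyl group.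
- The weak points are the bulk at C14 and the modest acyclic bias. They are met by a small, strongly nucleophilic phosphine, a flat ester at C16, and the fact that C10 can be equilibrated.

**C14=C10 and the C14 oxidation level (17 ⇒ 15 + 16; 15 ⇒ 13 via 14).** The enone is cut at its alkene into aldehyde 15 and phosphonate 16, and the aldehyde is traced to the free acid of 13. The phosphonate is preferred to the corresponding phosphorane because it reacts at room temperature. Enone 17 is a hexa-1,5-diene with two quaternary carbons at its centre and should not be heated. The precursor 13 already holds both carboxyl groups of C15 in differentiated form.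

**C3–C15 (13 ⇒ 10 via 11 and 12 ⇒ 6 + 9).** The bond between the two quaternary carbons is cut by an ester-enolate Claisen transform, giving mixed malonate 10, and 10 is split into allylic alcohol 6 and half-ester 9.
- A [3,3] shift is chosen over alkylation or conjugate addition because it forms a bond between two fully substituted carbons intramolecularly.
- It also carries the configuration of a secondary carbinol into C3 and relates C15 to it through a chair.
- The rearrangement leaves on C3 exactly the alkene that becomes C8, and on C15 one free acid (future C14) next to one ester (C16).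
- The forward reaction needs a ketene acetal of defined geometry, which the chelated malonate supplies, and a (Z)-alkene in 6.
- If the sense at C15 were reversed, the two carboxyl groups could exchange roles.

**Small fragments (6 ⇒ 5 ⇒ 4 ⇒ 3 ⇒ 1 + 2; 9 ⇒ 7 + 8; 21 ⇒ 18 + 19 via 20).** The (Z)-alkene of 6 is secured by passing through butenolide 4, made by ring-closing metathesis of ester 3 from (S)-but-3-en-2-ol 1 and acid 2. Reduction gives diol 5 and selective silylation gives 6. Half-ester 9 comes from dione 7 and alcohol 8. Allenoate 21 comes from propanoyl chloride 18 and ylide 19 through methylketene 20. All these precursors are purchasable, and the only stereocentre bought is that of 1.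

## Roads not taken

**Alternative 1:** The cut removes the two angular alkyl groups, the C15–methyl bond and the C3–C2 bond.
- Forward step: the tricyclic dienyl butenolide A2 (C3=C15 as the lactone alkene) takes a methyl cuprate at C15, and the lactone enolate is ethylated at C3. This gives the cis-fused lactone A1 without closing a ring.
- Merits: both quaternary carbons arise in one flask on a rigid frame. Their cis relation is enforced because the five-membered lactone can only be cis-fused.
- Where it is better: A1 is the lactone with its carbonyl at C4. Reduction to the lactol, olefination and oxidation of C16 would finish the synthesis with no protecting group at C4 or C16. The chosen plan has to keep a free C4 hydroxyl from attacking the C16 ester.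
- Weak points: A2 is a 2,4-dienoate, so addition at C9 competes with addition at C15, and both positions are fully substituted. The face of C15 is set only by C14. The enolate must be alkylated with a sluggish ethyl halide next to a new quaternary carbon, with C9 as a second nucleophilic site. A2 itself, with three stereocentres and a tetrasubstituted alkene, needs an enantioselective synthesis of its own.
- What the chosen plan sets against it: both quaternary carbons are made in one sigmatropic step with predictable relative and absolute configuration, before any ring exists.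

**Alternative 2:** The cut is the ring bond C3–C8.
- Forward step: substrate A4 carries a (Z)-bromoalkene at C8=C9 and a trisubstituted C3=C4 alkene on C15. Oxidative addition to zerovalent palladium, 6-exo insertion and β-hydride elimination towards C5 would give A3, which is the same compound as 31.
- Merits and where it is better: the last ring bond, quaternary C3 and the diene are made in one step. No oxygen function at C4 is ever needed, so the end of the synthesis is shorter than the three steps that take 27 to 31 here.
- Weak points: the insertion creates a quaternary carbon directly beside quaternary C15, the most demanding case for this reaction. The configuration at C3 depends only on the conformation of the closing ring, with no strong bias between ethyl and the chain. The geometry of C4=C5 and migration of the diene by hydride re-addition are not controlled. A4 needs a stereodefined bromoalkene, a stereodefined trisubstituted alkene and a lone quaternary C15 set against C14.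
- What the chosen plan sets against it: the ring closure at C8=C9 puts no stereocentre at stake, and C3 and C15 are made together.

**Alternative 3:** Three bonds are cut at once: C10–C14, C11–C12 and C12–C13.
- Forward step: acyclic dienyne A6 (propynyl on C15, a diene C8=C9–C10=C11 on C3) would react under carbon monoxide with [Rh(CO)2Cl]2. The alkyne and the outer (E)-propenyl alkene combine, and both rings close to bicyclic enone A5.
- Merits and where it is better: two rings and three C–C bonds form in one step, from an acyclic precursor that the same Claisen chemistry could supply. The chosen plan needs annulation, methylenation and metathesis for the same rings. The (E)-alkene geometry would give the trans relation of C10 and C11.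
- Weak points: A5 has the carbonyl at C12 and the alkene at C13=C14. The target needs C12=C13 and a hydrogen at C14 trans to that at C10. That means reducing a tetrasubstituted enone carbon next to quaternary C15 with control of the ring fusion, then moving the unsaturation. The face of the diene would be chosen by remote quaternary centres, and the internal alkyne on a quaternary carbon is a slow partner.
- What the chosen plan sets against it: the annulation gives the cyclopentene at the right oxidation pattern, with C14 set in a C–C bond-forming step beside C15. Only the ester-to-methyl change remains.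

Key step: step 11

## Route

Assumption: allenoate 21 is used as the racemate, because its axial chirality is erased when the phosphine adds to C12.

Step 1
Reactants: 1 (S)-but-3-en-2-ol; 2 2-methylidenebutanoic acid
Product: 3 (S)-but-3-en-2-yl 2-methylidenebutanoate
Conditions: DCC, DMAP (cat.), CH2Cl2, 0 °C → rt
Reagents that add atoms: none
Why: Steglich esterification of a secondary allylic alcohol; the carbinol C–O bond is not broken, so the S centre is kept.

Step 2
Reactants: 3 (S)-but-3-en-2-yl 2-methylidenebutanoate
Product: 4 (5S)-3-ethyl-5-methylfuran-2(5H)-one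
Conditions: second-generation Grubbs catalyst (5 mol %), CH2Cl2, 40 °C
Reagents that add atoms: none
Why: Ring-closing metathesis of an allyl 2-alkylacrylate to an α-substituted butenolide, driven by loss of ethene; the ring holds the future C4 and the carbinol carbon cis across the new alkene.

Step 3
Reactants: 4 (5S)-3-ethyl-5-methylfuran-2(5H)-one
Product: 5 (2Z,4S)-2-ethylpent-2-ene-1,4-diol
Conditions: iBu2AlH (4 equiv), CH2Cl2, −78 → 0 °C; aq. potassium sodium tartrate
Reagents that add atoms: none
Why: 1,2-Reduction of the unsaturated lactone through the lactol to the ene-diol; the Z geometry is inherited from the ring and the stereocentre is untouched.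

Step 4
Reactants: 5 (2Z,4S)-2-ethylpent-2-ene-1,4-diol
Product: 6 (2S,3Z)-4-(TBS-oxymethyl)hex-3-en-2-ol
Conditions: TBSCl (1.05 equiv), imidazole, CH2Cl2, −20 → 0 °C
Reagents that add atoms: tert-butyl(chloro)dimethylsilane, CC(C)(C)[Si](C)(C)Cl
Why: Silylation of the primary allylic hydroxyl in preference to the secondary one on steric grounds.

Step 5
Reactants: 7 2,2,5-trimethyl-1,3-dioxane-4,6-dione; 8 2-(trimethylsilyl)ethanol
Product: 9 2-methyl-3-oxo-3-[2-(trimethylsilyl)ethoxy]propanoic acid (racemic)
Conditions: toluene, 100 °C
Reagents that add atoms: none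
Why: Alcoholysis of the cyclic acylal with loss of acetone gives the malonic half-ester directly; the temperature stays below that of decarboxylation.

Step 6
Reactants: 6 (2S,3Z)-4-(TBS-oxymethyl)hex-3-en-2-ol; 9 2-methyl-3-oxo-3-[2-(trimethylsilyl)ethoxy]propanoic acid
Product: 10 mixed malonate (2S,3Z)-4-(TBS-oxymethyl)hex-3-en-2-yl 2-(trimethylsilyl)ethyl 2-methylpropanedioate (both epimers at the malonate carbon)
Conditions: DCC, DMAP (cat.), CH2Cl2, 0 °C → rt
Reagents that add atoms: none
Why: Steglich esterification; the malonate stereocentre does not matter because it becomes planar in the next step.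

Step 7
Reactants: 10 mixed malonate
Product: 13 acid (2S)-2-[(3S,4E)-3-(TBS-oxymethyl)hex-4-en-3-yl]-2-methyl-3-oxo-3-[2-(trimethylsilyl)ethoxy]propanoic acid, via silyl ketene acetal 11 (not isolated), via trimethylsilyl ester 12 (not isolated)
Conditions: LiN(SiMe3)2, THF, −78 °C; Me3SiCl, Et3N, −78 °C → rt; toluene, 80 °C; aq. citric acid
Reagents that add atoms: none
Why: Ireland–Claisen rearrangement: the malonate enolate is a chelate, so 11 has OSiMe3 cis to the second ester and the methyl cis to the allylic oxygen, and a chair with the carbinol methyl equatorial and the (Z)-CH2OTBS group axial forms C3–C15. The S carbinol centre is thereby transferred to C3, C15 is set relative to it with the new free acid in the place of C14, and the new alkene is E.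

Step 8
Reactants: 13 acid
Product: 15 aldehyde 2-(trimethylsilyl)ethyl (2S)-2-[(3S,4E)-3-(TBS-oxymethyl)hex-4-en-3-yl]-2-methyl-3-oxopropanoate, via acid chloride 14 (not isolated)
Conditions: 1-chloro-N,N,2-trimethylprop-1-en-1-amine, CH2Cl2, 0 °C → rt; then LiAlH(OtBu)3, THF, −78 °C
Reagents that add atoms: none
Why: Neutral acid chloride formation followed by partial reduction with the bulky alkoxyaluminium hydride, which stops at the aldehyde and leaves the ester, the silyl ether and the alkene alone; the quaternary α-carbon excludes ketene formation and epimerisation.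

Step 9
Reactants: 15 aldehyde; 16 dimethyl (2-oxopropyl)phosphonate
Product: 17 enone 2-(trimethylsilyl)ethyl (2R,3E)-2-[(3S,4E)-3-(TBS-oxymethyl)hex-4-en-3-yl]-2-methyl-5-oxohex-3-enoate
Conditions: LiCl, iPr2NEt, MeCN, rt
Reagents that add atoms: none
Why: Horner–Wadsworth–Emmons olefination under mild amine/LiCl conditions gives the (E)-enone from a non-enolisable aldehyde. Room temperature and a non-nucleophilic base avoid deformylation of 15 and Cope rearrangement of 17 across its C3–C15 bond.

Step 10
Reactants: 18 propanoyl chloride; 19 ethyl (triphenylphosphoranylidene)acetate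
Product: 21 ethyl penta-2,3-dienoate (racemic), via methylketene 20 (not isolated)
Conditions: Et3N, CH2Cl2, 0 °C → rt
Reagents that add atoms: none
Why: Dehydrochlorination gives the ketene, which undergoes a Wittig reaction with the stabilised ylide at its carbonyl to give the allenoate.

Step 11
Reactants: 17 enone; 21 ethyl penta-2,3-dienoate
Product: 22 cyclopentene ethyl (3R,4S,5R)-4-acetyl-3-methyl-5-[C15 side chain]cyclopent-1-ene-1-carboxylate (C15 R with methyl and CO2CH2CH2SiMe3; C3 S with ethyl, CH2OTBS and (E)-prop-1-enyl)
Conditions: PBu3 (30 mol %), 21 (3 equiv, slow addition), toluene, 50 °C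
Reagents that add atoms: none
Why: PBu3 adds to the central allene carbon C12 of 21 to give a phosphonium dienolate whose α-carbon C13 adds to C14 of 17; the resulting C10 enolate closes on the γ-carbon C11 of the vinylphosphonium, and proton shift from C13 to C12 followed by loss of PBu3 leaves C12=C13 and returns the catalyst. The closest known reaction type is the phosphine-catalysed (3+2) annulation of γ-substituted allenoates with β-substituted enones. The cyclopentene closes by 5-endo-trig attack of the enolate on the vinylphosphonium, the second stage of a stepwise (3+2) process. C14 is set in the first C–C bond formation by the adjacent quaternary C15: with C3 anti to the incoming C13, the flat ester lies on the flank the nucleophile passes and the methyl points towards C10, and the conformer with the ester anti leads to the same face, so 14R is expected. C10 comes out trans to C14 from the (E)-enone and, being α to the ketone, settles trans to both neighbours under the basic conditions. C11 is set in the ring closure, where its methyl takes the side away from the acetyl group and so ends cis to the C15 substituent across the ring, as in the cis-2,5 preference of such annulations. The step needs α- rather than γ-attack, which the γ-methyl group secures by shielding C11, and it needs a useful rate at a β-carbon flanked by a quaternary centre, which the small phosphine and slow addition of excess 21 are meant to provide.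

Step 12
Reactants: 22 cyclopentene with C10 acetyl
Product: 23 ethyl (3R,4S,5R)-3-methyl-4-(prop-1-en-2-yl)-5-[C15 side chain as in 22]cyclopent-1-ene-1-carboxylate
Conditions: Ph3PCH3Br, KOtBu, THF, 0 °C → rt
Reagents that add atoms: methyltriphenylphosphonium bromide, C[P+](c1ccccc1)(c1ccccc1)c1ccccc1.[Br-]
Why: Wittig methylenation of the methyl ketone; the two esters are not attacked, and any enolisation at C10 returns the thermodynamically preferred trans arrangement already present.

Step 13
Reactants: 23 isopropenyl cyclopentene
Product: 24 3-ethyl 4-[2-(trimethylsilyl)ethyl] (1R,3aR,4R,5S,7aS)-5-(TBS-oxymethyl)-5-ethyl-1,4,7-trimethyl-3a,4,5,7a-tetrahydro-1H-indene-3,4-dicarboxylate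
Conditions: second-generation Grubbs catalyst (10 mol %), toluene, 80 °C
Reagents that add atoms: none
Why: Ring-closing metathesis between the C3 propenyl group and the C9 methylidene forms the trisubstituted C8=C9 alkene of a six-membered ring with loss of propene; no stereocentre is involved, and the electron-poor C12=C13 alkene is inert.

Step 14
Reactants: 24 bicyclic diester
Product: 25 2-(trimethylsilyl)ethyl (1R,3aR,4R,5S,7aS)-5-(TBS-oxymethyl)-5-ethyl-3-(hydroxymethyl)-1,4,7-trimethyl-3a,4,5,7a-tetrahydro-1H-indene-4-carboxylate
Conditions: iBu2AlH (2.2 equiv), CH2Cl2, −78 °C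
Reagents that add atoms: none
Why: 1,2-Reduction of the conjugated ethyl ester to the allylic alcohol; the C16 ester sits on a quaternary carbon beside a second quaternary carbon and should be far slower to react at −78 °C.

Step 15
Reactants: 25 allylic alcohol
Product: 27 2-(trimethylsilyl)ethyl (1R,3aR,4R,5S,7aS)-5-(TBS-oxymethyl)-5-ethyl-1,3,4,7-tetramethyl-3a,4,5,7a-tetrahydro-1H-indene-4-carboxylate, via allylic methanesulfonate 26 (not isolated)
Conditions: MsCl, Et3N, THF, −20 °C; then LiEt3BH (1.2 equiv), −78 → 0 °C
Reagents that add atoms: none
Why: Sulfonylation and SN2 displacement by hydride at the primary allylic carbon give the C13 methyl group without allylic shift; the limited amount of hydride at low temperature spares the buried ester.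

Step 16
Reactants: 27 silyl ether
Product: 28 2-(trimethylsilyl)ethyl (1R,3aR,4R,5S,7aS)-5-ethyl-5-(hydroxymethyl)-1,3,4,7-tetramethyl-3a,4,5,7a-tetrahydro-1H-indene-4-carboxylate
Conditions: HF·pyridine, pyridine, THF, 0 °C → rt
Reagents that add atoms: none
Why: Buffered fluoride cleavage of the primary silyl ether; the 2-(trimethylsilyl)ethyl ester tolerates these conditions, and the neutral alcohol is taken on crude so that it has little time to add to the hindered ester.

Step 17
Reactants: 28 primary alcohol
Product: 29 2-(trimethylsilyl)ethyl (1R,3aR,4R,5S,7aS)-5-ethyl-5-formyl-1,3,4,7-tetramethyl-3a,4,5,7a-tetrahydro-1H-indene-4-carboxylate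
Conditions: Dess–Martin periodinane, NaHCO3, CH2Cl2, 0 °C → rt
Reagents that add atoms: none
Why: Mild oxidation of a neopentyl alcohol to the aldehyde, which cannot enolise or epimerise because C3 is quaternary.

Step 18
Reactants: 29 aldehyde; 30 diethyl [(2E)-3-phenylprop-2-en-1-yl]phosphonate
Product: 31 2-(trimethylsilyl)ethyl (1R,3aR,4R,5S,7aS)-5-ethyl-1,3,4,7-tetramethyl-5-[(1E,3E)-4-phenylbuta-1,3-dien-1-yl]-3a,4,5,7a-tetrahydro-1H-indene-4-carboxylate
Conditions: NaN(SiMe3)2, THF, −78 °C → rt
Reagents that add atoms: none
Why: Horner–Wadsworth–Emmons olefination with the allylic phosphonate anion forms C4=C5 with E geometry and keeps the E cinnamyl alkene; the aldehyde has no α-hydrogen, so the base can only add.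

Step 19
Reactants: 31 2-(trimethylsilyl)ethyl ester
Product: 32 (1R,3aR,4R,5S,7aS)-5-ethyl-1,3,4,7-tetramethyl-5-[(1E,3E)-4-phenylbuta-1,3-dien-1-yl]-3a,4,5,7a-tetrahydro-1H-indene-4-carboxylic acid
Conditions: Bu4NF, THF, 0 °C → rt; aq. NH4Cl
Reagents that add atoms: none
Why: Fluoride attacks silicon and the ester fragments to carboxylate, ethene and Me3SiF, so the hindered carbonyl need not be attacked; no stereocentre or alkene is touched.

## Compound list

1 | (S)-but-3-en-2-ol | C[C@H](O)C=C | starting material
2 | 2-methylidenebutanoic acid | CCC(=C)C(=O)O | starting material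
3 | (S)-but-3-en-2-yl 2-methylidenebutanoate | CCC(=C)C(=O)O[C@@H](C)C=C | intermediate
4 | (5S)-3-ethyl-5-methylfuran-2(5H)-one | CCC1=C[C@H](C)OC1=O | intermediate
5 | (2Z,4S)-2-ethylpent-2-ene-1,4-diol | CC/C(CO)=C/[C@H](C)O | intermediate
6 | (2S,3Z)-4-({[tert-butyl(dimethyl)silyl]oxy}methyl)hex-3-en-2-ol | CC/C(CO[Si](C)(C)C(C)(C)C)=C/[C@H](C)O | intermediate
7 | 2,2,5-trimethyl-1,3-dioxane-4,6-dione | CC1C(=O)OC(C)(C)OC1=O | starting material
8 | 2-(trimethylsilyl)ethanol | C[Si](C)(C)CCO | starting material
9 | 2-methyl-3-oxo-3-[2-(trimethylsilyl)ethoxy]propanoic acid (racemic) | CC(C(=O)O)C(=O)OCC[Si](C)(C)C | intermediate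
10 | (2S,3Z)-4-({[tert-butyl(dimethyl)silyl]oxy}methyl)hex-3-en-2-yl 2-(trimethylsilyl)ethyl 2-methylpropanedioate (both epimers at the malonate carbon) | CC/C(CO[Si](C)(C)C(C)(C)C)=C/[C@H](C)OC(=O)C(C)C(=O)OCC[Si](C)(C)C | intermediate
11 | silyl ketene acetal of 10 (OSiMe3 cis to the CO2CH2CH2SiMe3 group, methyl cis to the allylic oxygen) | C/C(C(=O)OCC[Si](C)(C)C)=C(/O[Si](C)(C)C)O[C@@H](C)/C=C(/CC)CO[Si](C)(C)C(C)(C)C | intermediate
12 | trimethylsilyl ester of acid 13 | CC[C@](CO[Si](C)(C)C(C)(C)C)(/C=C/C)[C@](C)(C(=O)OCC[Si](C)(C)C)C(=O)O[Si](C)(C)C | intermediate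
13 | (2S)-2-[(3S,4E)-3-({[tert-butyl(dimethyl)silyl]oxy}methyl)hex-4-en-3-yl]-2-methyl-3-oxo-3-[2-(trimethylsilyl)ethoxy]propanoic acid | CC[C@](CO[Si](C)(C)C(C)(C)C)(/C=C/C)[C@](C)(C(=O)OCC[Si](C)(C)C)C(=O)O | intermediate
14 | acid chloride of 13 | CC[C@](CO[Si](C)(C)C(C)(C)C)(/C=C/C)[C@](C)(C(=O)OCC[Si](C)(C)C)C(Cl)=O | intermediate
15 | 2-(trimethylsilyl)ethyl (2S)-2-[(3S,4E)-3-({[tert-butyl(dimethyl)silyl]oxy}methyl)hex-4-en-3-yl]-2-methyl-3-oxopropanoate (C14 aldehyde) | CC[C@](CO[Si](C)(C)C(C)(C)C)(/C=C/C)[C@](C)(C(=O)OCC[Si](C)(C)C)C=O | intermediate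
16 | dimethyl (2-oxopropyl)phosphonate | COP(=O)(CC(C)=O)OC | starting material
17 | 2-(trimethylsilyl)ethyl (2R,3E)-2-[(3S,4E)-3-({[tert-butyl(dimethyl)silyl]oxy}methyl)hex-4-en-3-yl]-2-methyl-5-oxohex-3-enoate (key-step enone) | CC[C@](CO[Si](C)(C)C(C)(C)C)(/C=C/C)[C@](C)(C(=O)OCC[Si](C)(C)C)/C=C/C(C)=O | intermediate
18 | propanoyl chloride | CCC(Cl)=O | starting material
19 | ethyl (triphenylphosphoranylidene)acetate | CCOC(=O)C=P(c1ccccc1)(c1ccccc1)c1ccccc1 | starting material
20 | methylketene (prop-1-en-1-one) | CC=C=O | intermediate
21 | ethyl penta-2,3-dienoate (racemic) | CC=C=CC(=O)OCC | intermediate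
22 | ethyl (3R,4S,5R)-4-acetyl-3-methyl-5-[(2R,3S,4E)-3-({[tert-butyl(dimethyl)silyl]oxy}methyl)-3-ethyl-2-methyl-1-oxo-1-[2-(trimethylsilyl)ethoxy]hex-4-en-2-yl]cyclopent-1-ene-1-carboxylate (key-step product) | CC[C@](CO[Si](C)(C)C(C)(C)C)(/C=C/C)[C@](C)(C(=O)OCC[Si](C)(C)C)[C@H]1C(C(=O)OCC)=C[C@@H](C)[C@@H]1C(C)=O | intermediate
23 | ethyl (3R,4S,5R)-3-methyl-4-(prop-1-en-2-yl)-5-[(2R,3S,4E)-3-({[tert-butyl(dimethyl)silyl]oxy}methyl)-3-ethyl-2-methyl-1-oxo-1-[2-(trimethylsilyl)ethoxy]hex-4-en-2-yl]cyclopent-1-ene-1-carboxylate | CC[C@](CO[Si](C)(C)C(C)(C)C)(/C=C/C)[C@](C)(C(=O)OCC[Si](C)(C)C)[C@H]1C(C(=O)OCC)=C[C@@H](C)[C@@H]1C(C)=C | intermediate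
24 | 3-ethyl 4-[2-(trimethylsilyl)ethyl] (1R,3aR,4R,5S,7aS)-5-({[tert-butyl(dimethyl)silyl]oxy}methyl)-5-ethyl-1,4,7-trimethyl-3a,4,5,7a-tetrahydro-1H-indene-3,4-dicarboxylate | CC[C@]1(CO[Si](C)(C)C(C)(C)C)C=C(C)[C@H]2[C@H](C)C=C(C(=O)OCC)[C@@H]2[C@@]1(C)C(=O)OCC[Si](C)(C)C | intermediate
25 | 2-(trimethylsilyl)ethyl (1R,3aR,4R,5S,7aS)-5-({[tert-butyl(dimethyl)silyl]oxy}methyl)-5-ethyl-3-(hydroxymethyl)-1,4,7-trimethyl-3a,4,5,7a-tetrahydro-1H-indene-4-carboxylate | CC[C@]1(CO[Si](C)(C)C(C)(C)C)C=C(C)[C@H]2[C@H](C)C=C(CO)[C@@H]2[C@@]1(C)C(=O)OCC[Si](C)(C)C | intermediate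
26 | methanesulfonate of allylic alcohol 25 | CC[C@]1(CO[Si](C)(C)C(C)(C)C)C=C(C)[C@H]2[C@H](C)C=C(COS(C)(=O)=O)[C@@H]2[C@@]1(C)C(=O)OCC[Si](C)(C)C | intermediate
27 | 2-(trimethylsilyl)ethyl (1R,3aR,4R,5S,7aS)-5-({[tert-butyl(dimethyl)silyl]oxy}methyl)-5-ethyl-1,3,4,7-tetramethyl-3a,4,5,7a-tetrahydro-1H-indene-4-carboxylate | CC[C@]1(CO[Si](C)(C)C(C)(C)C)C=C(C)[C@H]2[C@H](C)C=C(C)[C@@H]2[C@@]1(C)C(=O)OCC[Si](C)(C)C | intermediate
28 | 2-(trimethylsilyl)ethyl (1R,3aR,4R,5S,7aS)-5-ethyl-5-(hydroxymethyl)-1,3,4,7-tetramethyl-3a,4,5,7a-tetrahydro-1H-indene-4-carboxylate | CC[C@]1(CO)C=C(C)[C@H]2[C@H](C)C=C(C)[C@@H]2[C@@]1(C)C(=O)OCC[Si](C)(C)C | intermediate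
29 | 2-(trimethylsilyl)ethyl (1R,3aR,4R,5S,7aS)-5-ethyl-5-formyl-1,3,4,7-tetramethyl-3a,4,5,7a-tetrahydro-1H-indene-4-carboxylate | CC[C@]1(C=O)C=C(C)[C@H]2[C@H](C)C=C(C)[C@@H]2[C@@]1(C)C(=O)OCC[Si](C)(C)C | intermediate
30 | diethyl [(2E)-3-phenylprop-2-en-1-yl]phosphonate | CCOP(=O)(C/C=C/c1ccccc1)OCC | starting material
31 | 2-(trimethylsilyl)ethyl (1R,3aR,4R,5S,7aS)-5-ethyl-1,3,4,7-tetramethyl-5-[(1E,3E)-4-phenylbuta-1,3-dien-1-yl]-3a,4,5,7a-tetrahydro-1H-indene-4-carboxylate | CC[C@]1(/C=C/C=C/c2ccccc2)C=C(C)[C@H]2[C@H](C)C=C(C)[C@@H]2[C@@]1(C)C(=O)OCC[Si](C)(C)C | intermediate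
32 | (1R,3aR,4R,5S,7aS)-5-ethyl-1,3,4,7-tetramethyl-5-[(1E,3E)-4-phenylbuta-1,3-dien-1-yl]-3a,4,5,7a-tetrahydro-1H-indene-4-carboxylic acid | CC[C@]1(/C=C/C=C/c2ccccc2)C=C(C)[C@H]2[C@H](C)C=C(C)[C@@H]2[C@@]1(C)C(=O)O | target

## Step count and risks

Total: 19 steps. Longest linear sequence: 17 steps (steps 1–4, 6–9 and 11–19, from 1 to 32). Steps 5 and 10 make the side fragments 9 and 21.

**Step 11 (key step).**
- Risk: addition at C14, a β-carbon flanked by a quaternary centre, may be so slow that oligomerisation or isomerisation of the allenoate uses up 21 first. Discrimination between the two enone faces rests on an acyclic model and may be incomplete.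
- Fallback: this sets out from 15 and returns at 22. Knoevenagel condensation of 15 with pentane-2,4-dione (TiCl4, pyridine, THF) gives the alkylidene diketone F1. F1 is a doubly activated acceptor with no alkene geometry to control. Its PBu3-catalysed annulation with 21 gives the 10,10-diacetyl cyclopentene F2. Retro-Claisen removal of one acetyl group (NaOEt, EtOH), with protonation at C10 under equilibrating conditions, gives 22.

**Step 7.**
- Risk: loss of control at C15, through a boat-like transition state or through the ketene acetal of the other geometry. Decarboxylation of the malonic half-ester may occur if the mixture is overheated.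
- Fallback: this sets out from 10 and returns at 15. It turns the unwanted outcome to use, because the two carboxyl groups on C15 can exchange roles. The C15-epimeric acid F3 is reduced at its ester with LiBH4 in the presence of the lithium carboxylate, giving hydroxy acid F4. The acid is esterified with 2-(trimethylsilyl)ethyl 2,2,2-trichloroacetimidate to hydroxy ester F5. Dess–Martin oxidation of F5 gives 15. Either epimer from the rearrangement therefore reaches the same aldehyde.

**Step 13.**
- Risk: slow initiation on two hindered alkenes (a 1,2-disubstituted one on a quaternary carbon and a 1,1-disubstituted one). Catalyst decay or intermolecular metathesis may then take over.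
- Fallback: this sets out from 22 and returns at 24. Ozonolysis of the propenyl group (O3, CH2Cl2/MeOH, −78 °C; Me2S) gives keto aldehyde F6; the conjugated C12=C13 alkene is much less reactive. Intramolecular McMurry coupling of F6 (TiCl3, Zn–Cu, 1,2-dimethoxyethane, reflux, high dilution) joins C8 and C9 to give 24.

**Step 14.**
- Risk: incomplete discrimination between the two esters, with reduction at C16 as well.
- Fallback: this sets out from 24 and returns at 25. LiOH in aqueous THF hydrolyses only the unhindered conjugated ethyl ester, giving the C13 carboxylic acid F7. Isobutyl chloroformate and N-methylmorpholine convert F7 into the mixed anhydride F8, which NaBH4 reduces to 25. None of these reagents can reach the C16 ester.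

**Step 16.**
- Risk: lactonisation of the freed C4 hydroxyl onto the cis C16 ester, with loss of 2-(trimethylsilyl)ethanol.
- Fallback: this sets out from 27 and returns at 32. Excess Bu4NF removes both silyl groups and gives the hydroxy acid F9, which is kept as its carboxylate salt and so cannot lactonise. Dess–Martin oxidation gives the aldehyde acid, which exists as the pseudo-acid (hydroxy lactone) F10. Olefination with an excess of the sodium anion of 30 opens F10 to the aldehyde carboxylate and gives 32 directly after acidification.

## Further compounds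

F1 | step 11 | 2-(trimethylsilyl)ethyl (2R)-3-acetyl-2-[(3S,4E)-3-({[tert-butyl(dimethyl)silyl]oxy}methyl)hex-4-en-3-yl]-2-methyl-5-oxohex-3-enoate (alkylidene diketone) | CC[C@](CO[Si](C)(C)C(C)(C)C)(/C=C/C)[C@](C)(C(=O)OCC[Si](C)(C)C)C=C(C(C)=O)C(C)=O
F2 | step 11 | 10,10-diacetyl analogue of 22 (ethyl 4,4-diacetyl-3-methyl-5-[C15 side chain]cyclopent-1-ene-1-carboxylate) | CC[C@](CO[Si](C)(C)C(C)(C)C)(/C=C/C)[C@](C)(C(=O)OCC[Si](C)(C)C)[C@H]1C(C(=O)OCC)=C[C@@H](C)C1(C(C)=O)C(C)=O
F3 | step 7 | C15 epimer of acid 13 | CC[C@](CO[Si](C)(C)C(C)(C)C)(/C=C/C)[C@@](C)(C(=O)OCC[Si](C)(C)C)C(=O)O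
F4 | step 7 | 2-[(3S,4E)-3-({[tert-butyl(dimethyl)silyl]oxy}methyl)hex-4-en-3-yl]-3-hydroxy-2-methylpropanoic acid (C16 acid, C14 alcohol) | CC[C@](CO[Si](C)(C)C(C)(C)C)(/C=C/C)[C@@](C)(CO)C(=O)O
F5 | step 7 | 2-(trimethylsilyl)ethyl ester of F4 (alcohol corresponding to aldehyde 15) | CC[C@](CO[Si](C)(C)C(C)(C)C)(/C=C/C)[C@@](C)(CO)C(=O)OCC[Si](C)(C)C
F6 | step 13 | keto aldehyde: analogue of 22 with a formyl group (C8) in place of the propenyl group on C3 | CC[C@](CO[Si](C)(C)C(C)(C)C)(C=O)[C@](C)(C(=O)OCC[Si](C)(C)C)[C@H]1C(C(=O)OCC)=C[C@@H](C)[C@@H]1C(C)=O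
F7 | step 14 | C13 carboxylic acid from 24 (C16 ester intact) | CC[C@]1(CO[Si](C)(C)C(C)(C)C)C=C(C)[C@H]2[C@H](C)C=C(C(=O)O)[C@@H]2[C@@]1(C)C(=O)OCC[Si](C)(C)C
F8 | step 14 | isobutyl carbonic mixed anhydride of F7 | CC[C@]1(CO[Si](C)(C)C(C)(C)C)C=C(C)[C@H]2[C@H](C)C=C(C(=O)OC(=O)OCC(C)C)[C@@H]2[C@@]1(C)C(=O)OCC[Si](C)(C)C
F9 | step 16 | (1R,3aR,4R,5S,7aS)-5-ethyl-5-(hydroxymethyl)-1,3,4,7-tetramethyl-3a,4,5,7a-tetrahydro-1H-indene-4-carboxylic acid (handled as its tetrabutylammonium salt) | CC[C@]1(CO)C=C(C)[C@H]2[C@H](C)C=C(C)[C@@H]2[C@@]1(C)C(=O)O
F10 | step 16 | pseudo-acid: hydroxy lactone between C16 and the C4 aldehyde (both configurations at C4) | CC[C@]12C=C(C)[C@H]3[C@H](C)C=C(C)[C@@H]3[C@@]1(C)C(=O)OC2O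
A1 | alternative 1 | cis-fused lactone with both quaternary centres (carbonyl at C4, oxygen on C16) | CC[C@]12C=C(C)[C@H]3[C@H](C)C=C(C)[C@@H]3[C@@]1(C)COC2=O
A2 | alternative 1 | tricyclic dienyl butenolide with C3=C15 | O=C1OCC2=C1C=C(C)[C@H]1[C@H](C)C=C(C)[C@H]21
A3 | alternative 2 | 2-(trimethylsilyl)ethyl ester of the target (identical with 31) | CC[C@]1(/C=C/C=C/c2ccccc2)C=C(C)[C@H]2[C@H](C)C=C(C)[C@@H]2[C@@]1(C)C(=O)OCC[Si](C)(C)C
A4 | alternative 2 | cyclopentene with a (Z)-2-bromo-1-methylvinyl group on C10 and, on C14, quaternary C15 bearing methyl, CO2CH2CH2SiMe3 and the (E)-C3=C4 alkene with ethyl and a cinnamylmethyl chain | C[Si](C)(C)CCOC(=O)[C@@](C)(/C(CC)=C/C/C=C/c1ccccc1)[C@H]1C(C)=C[C@@H](C)[C@@H]1/C(C)=C\Br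
A5 | alternative 3 | bicyclic enone with the ketone at C12 and the alkene at C13=C14 | CC[C@]1(CO[Si](C)(C)C(C)(C)C)C=C(C)[C@H]2[C@H](C)C(=O)C(C)=C2[C@@]1(C)C(=O)OC
A6 | alternative 3 | acyclic dienyne: propynyl on C15, (Z,E)-diene C8=C9–C10=C11 on C3 | CC[C@](CO[Si](C)(C)C(C)(C)C)(/C=C(C)\C=C\C)[C@](C)(C(=O)OC)C#CC
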